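Everything rests on closing ring A at the bond between the C3 methylene and the C4 carbonyl carbon (eudesmane numbering). The key step exploits ring A's 4-hydroxycyclohexanone pattern: between the C1 carbinol and the C4 ketone lie only the unfunctionalised C2 and C3, so C3 can be a primary alkylsamarium and C4 an ester. One samarium diiodide-promoted intramolecular acyl substitution turns a monocyclic iodo diester, whose trans C5/C10 centres come from a catalytic asymmetric Diels–Alder reaction and whose C1 carbinol from a CBS reduction, into the trans-fused 4-decalone. The rigid bicycle then directs α-face oxygenation of ring B at C6 and C8.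

Key step: step 9

Remark on the chemistry: eudesmane numbering is used throughout (C1 carbinol, C4 ketone, C5/C10 ring fusion, C6 and C8 oxygenated, C7 acrylate-bearing, C11–C13 acrylate carbons, C14 angular methyl); β means the face of the C10 methyl group, α the opposite face.

Step 1
Reactants: 1 buta-2,3-dien-1-ol; 2 trimethyl orthoacetate
Product: 4 methyl 3-methylenepent-4-enoate, via mixed ketene acetal 3 (not isolated)
Conditions: 2 (4 equiv), EtCO2H (5 mol%), 140 °C, MeOH distilled off
Reagents that add atoms: none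
Why: Johnson–Claisen rearrangement: acid-catalysed alcohol exchange and loss of methanol give ketene acetal 3, whose [3,3]-sigmatropic shift onto the central allene carbon should deliver the 2-substituted buta-1,3-diene; no stereocentre is formed.

Step 2
Reactants: 5 methyl 3-methylbut-2-enoate
Product: 6 methyl (E)-3-methyl-4-oxobut-2-enoate
Conditions: SeO2 (1.2 equiv), 1,4-dioxane, reflux
Reagents that add atoms: selenium dioxide O=[Se]=O
Why: Riley allylic oxidation (ene reaction then [2,3]-shift) should oxidise the methyl group trans to the ester, so aldehyde and ester end up (E); this alkene geometry later fixes the trans C5/C10 relationship.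

Step 3
Reactants: 4 methyl 3-methylenepent-4-enoate; 6 methyl (E)-3-methyl-4-oxobut-2-enoate
Product: 7 methyl (1R,6R)-6-formyl-3-(2-methoxy-2-oxoethyl)-6-methylcyclohex-3-ene-1-carboxylate
Conditions: (3aS)-1-(2-methylphenyl)-3,3-diphenyltetrahydro-1H,3H-pyrrolo[1,2-c][1,3,2]oxazaborole (20 mol%), HNTf2 (18 mol%), 4 (1.5 equiv), CH2Cl2, −78 → −40 °C
Reagents that add atoms: none
Why: Catalytic enantioselective Diels–Alder reaction: the cationic oxazaborolidine should bind the formyl group of 6 and expose the Re face of the formyl-bearing alkene carbon (the sense expected for 2-substituted acroleins with this catalyst antipode; the (3aR) catalyst would be used if the sense proved opposite), the aldehyde directs the 2-substituted diene to the "para" adduct, and suprafacial addition to the (E)-alkene sets C10 (methyl β, formyl α) and C5 (ester β) trans in one step.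

Step 4
Reactants: 7 methyl (1R,6R)-6-formyl-3-(2-methoxy-2-oxoethyl)-6-methylcyclohex-3-ene-1-carboxylate
Product: 8 methyl (1R,6R)-6-(1-hydroxyprop-2-en-1-yl)-3-(2-methoxy-2-oxoethyl)-6-methylcyclohex-3-ene-1-carboxylate (both carbinol epimers)
Conditions: CH2=CHMgBr (1.2 equiv), THF, −78 °C; then sat. aq. NH4Cl
Reagents that add atoms: vinylmagnesium bromide C=C[Mg]Br
Why: Grignard 1,2-addition to the aldehyde should be far faster at −78 °C than attack on either ester, and the carbinol configuration is immaterial because step 5 oxidises it.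

Step 5
Reactants: 8 methyl (1R,6R)-6-(1-hydroxyprop-2-en-1-yl)-3-(2-methoxy-2-oxoethyl)-6-methylcyclohex-3-ene-1-carboxylate
Product: 9 methyl (1R,6R)-6-acryloyl-3-(2-methoxy-2-oxoethyl)-6-methylcyclohex-3-ene-1-carboxylate
Conditions: Dess–Martin periodinane (1.3 equiv), CH2Cl2, 0 °C → rt
Reagents that add atoms: none
Why: Dess–Martin oxidation of the secondary allylic alcohol under neutral conditions should give the vinyl ketone without epimerising C5.

Step 6
Reactants: 9 methyl (1R,6R)-6-acryloyl-3-(2-methoxy-2-oxoethyl)-6-methylcyclohex-3-ene-1-carboxylate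
Product: 11 methyl (1R,6R)-6-(3-iodopropanoyl)-3-(2-methoxy-2-oxoethyl)-6-methylcyclohex-3-ene-1-carboxylate, via silyl enol ether 10 (not isolated)
Conditions: Me3SiI (1.2 equiv), CH2Cl2, −78 → −40 °C; then 0.5 M HCl, 0 °C
Reagents that add atoms: iodotrimethylsilane C[Si](C)(C)I
Why: 1,4-Addition of iodotrimethylsilane to the enone gives β-iodo silyl enol ether 10, and mild acid hydrolysis should release the β-iodo ketone, so the C3 leaving group is installed without base.

Step 7
Reactants: 11 methyl (1R,6R)-6-(3-iodopropanoyl)-3-(2-methoxy-2-oxoethyl)-6-methylcyclohex-3-ene-1-carboxylate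
Product: 12 methyl (1R,6R)-6-[(1R)-1-hydroxy-3-iodopropyl]-3-(2-methoxy-2-oxoethyl)-6-methylcyclohex-3-ene-1-carboxylate
Conditions: (3aS)-1-methyl-3,3-diphenyltetrahydro-1H,3H-pyrrolo[1,2-c][1,3,2]oxazaborole (20 mol%), catecholborane (1.5 equiv), toluene, −40 °C; then MeOH, pH 7 buffer
Reagents that add atoms: none
Why: Corey–Bakshi–Shibata reduction: the ketone should coordinate to the catalyst boron through the lone pair remote from the quaternary C10 (large group versus the iodoethyl arm), so hydride from catecholborane is delivered to one face and C1 is set as (R), the 1β-oxygen of the target, by reagent control.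

Step 8
Reactants: 12 methyl (1R,6R)-6-[(1R)-1-hydroxy-3-iodopropyl]-3-(2-methoxy-2-oxoethyl)-6-methylcyclohex-3-ene-1-carboxylate
Product: 13 methyl (1R,6R)-6-[(1R)-1-(tert-butyldimethylsilyloxy)-3-iodopropyl]-3-(2-methoxy-2-oxoethyl)-6-methylcyclohex-3-ene-1-carboxylate
Conditions: TBSOTf (1.3 equiv), 2,6-lutidine (2 equiv), CH2Cl2, −78 → 0 °C
Reagents that add atoms: tert-butyldimethylsilyl trifluoromethanesulfonate CC(C)(C)[Si](C)(C)OS(=O)(=O)C(F)(F)F
Why: Silyl triflate/2,6-lutidine silylation should cap the hindered neopentylic carbinol without forming the alkoxide that could close an oxetane onto C3 or a lactone onto the C4 ester.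

Step 9
Reactants: 13 methyl (1R,6R)-6-[(1R)-1-(tert-butyldimethylsilyloxy)-3-iodopropyl]-3-(2-methoxy-2-oxoethyl)-6-methylcyclohex-3-ene-1-carboxylate
Product: 15 methyl 1β-(tert-butyldimethylsilyloxy)-4-oxo-13,15-dinor-5α-eudesm-7-en-12-oate, via alkylsamarium diiodide 14 (not isolated)
Conditions: SmI2 (2.5 equiv), Fe(dbm)3 (3 mol%; dbm = 1,3-diphenylpropane-1,3-dionate), THF, −30 → 0 °C; then 0.1 M HCl
Reagents that add atoms: none
Why: Two electron transfers from divalent samarium (accelerated by Fe(dbm)3) turn the primary iodide into alkylsamarium 14, which adds to the C4 ester carbonyl through a chair-like six-membered transition state; the resulting samarium hemiketalate resists further reduction and collapses to the ketone with loss of methoxide on work-up. The closest known reaction type is the samarium diiodide-promoted intramolecular nucleophilic acyl substitution (intramolecular Barbier reaction) of ω-iodo esters. Ring A is closed in the 6-exo-trig mode. No new stereocentre is formed: the trans relationship of the C5 ester and the C10 carbinol arm fixed in the Diels–Alder step becomes the trans ring fusion (5α-H, 10β-methyl), and C1 keeps the configuration from the CBS reduction. The step needs chemoselectivity for the C4 ester over the C12 ester and the C7=C8 alkene: only the C4 carbonyl can be reached through a six-membered ring (the C12 ester would need a nine-membered one), fast reduction of the primary radical to the organosamarium should outrun 6-exo radical attack on the trisubstituted alkene, and the non-basic medium avoids epimerisation at C5.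

Step 10
Reactants: 15 methyl 1β-(tert-butyldimethylsilyloxy)-4-oxo-13,15-dinor-5α-eudesm-7-en-12-oate
Product: 16 methyl 1β-(tert-butyldimethylsilyloxy)-4,4-(ethylenedioxy)-13,15-dinor-5α-eudesm-7-en-12-oate
Conditions: Me3SiOCH2CH2OSiMe3 (2 equiv), Me3SiOTf (5 mol%), CH2Cl2, −78 → −20 °C; pyridine quench
Reagents that add atoms: 1,2-bis(trimethylsilyloxy)ethane C[Si](C)(C)OCCO[Si](C)(C)C
Why: Noyori ketalisation (silyl triflate-catalysed exchange with the bis-silyl glycol) should protect the hindered C4 ketone at low temperature without enolisation toward C5, as needed for the enolate and borane steps that follow.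

Step 11
Reactants: 16 methyl 1β-(tert-butyldimethylsilyloxy)-4,4-(ethylenedioxy)-13,15-dinor-5α-eudesm-7-en-12-oate
Product: 17 methyl 1β-(tert-butyldimethylsilyloxy)-7α,8α-epoxy-4,4-(ethylenedioxy)-13,15-dinor-5α-eudesman-12-oate
Conditions: mCPBA (1.2 equiv), NaHCO3, CH2Cl2, 0 °C
Reagents that add atoms: 3-chloroperoxybenzoic acid OOC(=O)c1cccc(Cl)c1
Why: Prilezhaev epoxidation of the only alkene should occur on the α-face because the axial C10 methyl shields the β-face at C8 of the rigid trans-decalin, which fixes the C8–O bond as α.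

Step 12
Reactants: 17 methyl 1β-(tert-butyldimethylsilyloxy)-7α,8α-epoxy-4,4-(ethylenedioxy)-13,15-dinor-5α-eudesman-12-oate
Product: 20 methyl 1β-(tert-butyldimethylsilyloxy)-4,4-(ethylenedioxy)-8α-hydroxy-13,15-dinor-5α-eudesm-6-en-12-oate, via lithium 8-alkoxide 18 (not isolated), via dilithium dienolate 19 (not isolated)
Conditions: LiN(iPr)2 (3 equiv), THF/DMPU (6:1), −78 → −40 °C; then AcOH (8 equiv), −78 °C
Reagents that add atoms: none
Why: Ester enolate formation triggers E1cB opening of the β,γ-epoxy ester to alkoxide 18, excess base removes a C6 proton at once to give dienolate 19 (in which the ester is masked against attack by the 8-alkoxide), and kinetic α-protonation should return the deconjugated ester with the C6=C7 alkene, so the epoxide is isomerised to the transposed allylic alcohol with the C8 configuration untouched.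

Step 13
Reactants: 20 methyl 1β-(tert-butyldimethylsilyloxy)-4,4-(ethylenedioxy)-8α-hydroxy-13,15-dinor-5α-eudesm-6-en-12-oate
Product: 22 methyl 1β-(tert-butyldimethylsilyloxy)-4,4-(ethylenedioxy)-6α,8α-dihydroxy-13,15-dinor-5α,7αH-eudesman-12-oate, via C6 organoborane 21 (not isolated)
Conditions: BH3·THF (3 equiv), THF, 0 °C; then 30% H2O2, 3 M aq. NaOAc, 0 °C → rt
Reagents that add atoms: hydrogen peroxide OO
Why: Brown hydroboration–oxidation: boron should add to the less substituted C6 and hydrogen to C7 syn from the α-face (the axial C10 methyl blocks the β-face at C6), so oxidation with retention sets 6α-OH and 7α-H, completing the all-equatorial C6–C7–C8 array.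

Step 14
Reactants: 22 methyl 1β-(tert-butyldimethylsilyloxy)-4,4-(ethylenedioxy)-6α,8α-dihydroxy-13,15-dinor-5α,7αH-eudesman-12-oate
Product: 25 methyl 1β-(tert-butyldimethylsilyloxy)-4,4-(ethylenedioxy)-6α,8α-dihydroxy-15-nor-5α,7αH-eudesm-11(13)-en-12-oate, via Mannich base 23 (not isolated), via trimethylammonium iodide 24 (not isolated)
Conditions: 22 added to LiN(iPr)2 (3.3 equiv), THF, −78 °C; CH2=NMe2+ I− (4 equiv), −78 → −20 °C; then AcOH (4 equiv), −78 °C; then MeI (10 equiv), MeOH, rt; then aq. NaHCO3, CH2Cl2, rt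
Reagents that add atoms: N,N-dimethylmethyleneiminium iodide C=[N+](C)C.[I-]
Why: α-Methylenation of the ester: the lithium enolate (formed beside the two alkoxides, towards which it is inert) undergoes a Mannich reaction with the iminium salt, the cold acidic quench limits lactonisation of the γ-hydroxy ester, and N-methylation followed by E1cB loss of trimethylamine should give the 11(13)-methylene ester without affecting C7.

Step 15
Reactants: 26 methyl 2-(hydroxymethyl)acrylate
Product: 27 methyl 2-[(tert-butyldimethylsilyloxy)methyl]acrylate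
Conditions: TBSCl (1.2 equiv), imidazole (2 equiv), CH2Cl2, 0 °C → rt
Reagents that add atoms: tert-butyldimethylsilyl chloride CC(C)(C)[Si](C)(C)Cl
Why: Routine silylation of the primary allylic alcohol; no stereocentre is involved.

Step 16
Reactants: 27 methyl 2-[(tert-butyldimethylsilyloxy)methyl]acrylate
Product: 28 2-[(tert-butyldimethylsilyloxy)methyl]acrylic acid
Conditions: LiOH·H2O (1.5 equiv), THF/H2O (3:1), 0 °C; then 1 M HCl to pH 3
Reagents that add atoms: lithium hydroxide [Li+].[OH-]
Why: Saponification of the unhindered methyl ester at 0 °C should leave the silyl ether intact and give the acid after careful acidification.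

Step 17
Reactants: 25 methyl 1β-(tert-butyldimethylsilyloxy)-4,4-(ethylenedioxy)-6α,8α-dihydroxy-15-nor-5α,7αH-eudesm-11(13)-en-12-oate; 28 2-[(tert-butyldimethylsilyloxy)methyl]acrylic acid
Product: 29 methyl 1β-(tert-butyldimethylsilyloxy)-8α-{2-[(tert-butyldimethylsilyloxy)methyl]acryloyloxy}-4,4-(ethylenedioxy)-6α-hydroxy-15-nor-5α,7αH-eudesm-11(13)-en-12-oate
Conditions: 28 (1.2 equiv), DCC (1.3 equiv), DMAP (0.2 equiv), CH2Cl2, 0 °C
Reagents that add atoms: none
Why: Steglich esterification: the C8 hydroxyl (flanked by the C9 methylene) should react in preference to the C6 hydroxyl, which lies between two tertiary carbons and next to the C4 dioxolane, so the ester is placed at C8 with its configuration retained.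

Step 18
Reactants: 29 methyl 1β-(tert-butyldimethylsilyloxy)-8α-{2-[(tert-butyldimethylsilyloxy)methyl]acryloyloxy}-4,4-(ethylenedioxy)-6α-hydroxy-15-nor-5α,7αH-eudesm-11(13)-en-12-oate
Product: 30 methyl 1β,6α-dihydroxy-8α-[2-(hydroxymethyl)acryloyloxy]-4-oxo-15-nor-5α,7αH-eudesm-11(13)-en-12-oate (CNP0144895.1)
Conditions: 48% aq. HF, MeCN, 0 °C → rt
Reagents that add atoms: water O
Why: Aqueous HF should cleave both silyl ethers and hydrolyse the strained C4 dioxolane (1,3-diaxial to the C10 methyl) in one acidic operation that spares the two acrylates, the methyl ester and the β-hydroxy ketone.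

Compound list

1 | buta-2,3-dien-1-ol | C=C=CCO | starting material
2 | trimethyl orthoacetate | CC(OC)(OC)OC | starting material
3 | 1-(buta-2,3-dien-1-yloxy)-1-methoxyethene (mixed ketene acetal) | C=C(OC)OCC=C=C | intermediate
4 | methyl 3-methylenepent-4-enoate | C=CC(=C)CC(=O)OC | intermediate
5 | methyl 3-methylbut-2-enoate | CC(C)=CC(=O)OC | starting material
6 | methyl (E)-3-methyl-4-oxobut-2-enoate | O=C/C(C)=C/C(=O)OC | intermediate
7 | methyl (1R,6R)-6-formyl-3-(2-methoxy-2-oxoethyl)-6-methylcyclohex-3-ene-1-carboxylate (formyl and ring ester trans) | O=C[C@]1(C)CC=C(CC(=O)OC)C[C@H]1C(=O)OC | intermediate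
8 | methyl (1R,6R)-6-(1-hydroxyprop-2-en-1-yl)-3-(2-methoxy-2-oxoethyl)-6-methylcyclohex-3-ene-1-carboxylate (both carbinol epimers) | C=CC(O)[C@]1(C)CC=C(CC(=O)OC)C[C@H]1C(=O)OC | intermediate
9 | methyl (1R,6R)-6-acryloyl-3-(2-methoxy-2-oxoethyl)-6-methylcyclohex-3-ene-1-carboxylate | C=CC(=O)[C@]1(C)CC=C(CC(=O)OC)C[C@H]1C(=O)OC | intermediate
10 | methyl (1R,6R)-6-[3-iodo-1-(trimethylsilyloxy)prop-1-en-1-yl]-3-(2-methoxy-2-oxoethyl)-6-methylcyclohex-3-ene-1-carboxylate (enol ether geometry open) | C[Si](C)(C)OC(=CCI)[C@]1(C)CC=C(CC(=O)OC)C[C@H]1C(=O)OC | intermediate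
11 | methyl (1R,6R)-6-(3-iodopropanoyl)-3-(2-methoxy-2-oxoethyl)-6-methylcyclohex-3-ene-1-carboxylate | ICCC(=O)[C@]1(C)CC=C(CC(=O)OC)C[C@H]1C(=O)OC | intermediate
12 | methyl (1R,6R)-6-[(1R)-1-hydroxy-3-iodopropyl]-3-(2-methoxy-2-oxoethyl)-6-methylcyclohex-3-ene-1-carboxylate | ICC[C@@H](O)[C@]1(C)CC=C(CC(=O)OC)C[C@H]1C(=O)OC | intermediate
13 | methyl (1R,6R)-6-[(1R)-1-(tert-butyldimethylsilyloxy)-3-iodopropyl]-3-(2-methoxy-2-oxoethyl)-6-methylcyclohex-3-ene-1-carboxylate | ICC[C@@H](O[Si](C)(C)C(C)(C)C)[C@]1(C)CC=C(CC(=O)OC)C[C@H]1C(=O)OC | intermediate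
14 | alkylsamarium diiodide derived from 13 (samarium in place of iodine at C3) | I[Sm](I)CC[C@@H](O[Si](C)(C)C(C)(C)C)[C@]1(C)CC=C(CC(=O)OC)C[C@H]1C(=O)OC | intermediate
15 | methyl 1β-(tert-butyldimethylsilyloxy)-4-oxo-13,15-dinor-5α-eudesm-7-en-12-oate (trans-fused, 10β-methyl) | C1(CC(=O)OC)=CC[C@@]2(C)[C@H](O[Si](C)(C)C(C)(C)C)CCC(=O)[C@@H]2C1 | intermediate
16 | methyl 1β-(tert-butyldimethylsilyloxy)-4,4-(ethylenedioxy)-13,15-dinor-5α-eudesm-7-en-12-oate | C1(CC(=O)OC)=CC[C@@]2(C)[C@H](O[Si](C)(C)C(C)(C)C)CCC3(OCCO3)[C@@H]2C1 | intermediate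
17 | methyl 1β-(tert-butyldimethylsilyloxy)-7α,8α-epoxy-4,4-(ethylenedioxy)-13,15-dinor-5α-eudesman-12-oate | O1[C@H]2C[C@@]3(C)[C@H](O[Si](C)(C)C(C)(C)C)CCC4(OCCO4)[C@@H]3C[C@@]12CC(=O)OC | intermediate
18 | lithium 8α-alkoxide of the 7(11)-alkylidene ester (alkene geometry open) | [Li+].[O-][C@H]1C[C@@]2(C)[C@H](O[Si](C)(C)C(C)(C)C)CCC3(OCCO3)[C@@H]2CC1=CC(=O)OC | intermediate
19 | dilithium 8α-alkoxide 6,11-dienolate | [Li+].[Li+].[O-][C@H]1C[C@@]2(C)[C@H](O[Si](C)(C)C(C)(C)C)CCC3(OCCO3)[C@@H]2C=C1C=C([O-])OC | intermediate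
20 | methyl 1β-(tert-butyldimethylsilyloxy)-4,4-(ethylenedioxy)-8α-hydroxy-13,15-dinor-5α-eudesm-6-en-12-oate | O[C@H]1C[C@@]2(C)[C@H](O[Si](C)(C)C(C)(C)C)CCC3(OCCO3)[C@@H]2C=C1CC(=O)OC | intermediate
21 | 6α-boryl 8α-boryloxy adduct of 20 (simplest representative of the organoborane) | BO[C@H]1C[C@@]2(C)[C@H](O[Si](C)(C)C(C)(C)C)CCC3(OCCO3)[C@@H]2[C@@H](B)[C@@H]1CC(=O)OC | intermediate
22 | methyl 1β-(tert-butyldimethylsilyloxy)-4,4-(ethylenedioxy)-6α,8α-dihydroxy-13,15-dinor-5α,7αH-eudesman-12-oate | O[C@H]1C[C@@]2(C)[C@H](O[Si](C)(C)C(C)(C)C)CCC3(OCCO3)[C@@H]2[C@@H](O)[C@@H]1CC(=O)OC | intermediate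
23 | 11-[(dimethylamino)methyl] derivative of 22 (C11 epimers) | O[C@H]1C[C@@]2(C)[C@H](O[Si](C)(C)C(C)(C)C)CCC3(OCCO3)[C@@H]2[C@@H](O)[C@@H]1C(CN(C)C)C(=O)OC | intermediate
24 | 11-[(trimethylammonio)methyl] iodide derived from 23 | [I-].O[C@H]1C[C@@]2(C)[C@H](O[Si](C)(C)C(C)(C)C)CCC3(OCCO3)[C@@H]2[C@@H](O)[C@@H]1C(C[N+](C)(C)C)C(=O)OC | intermediate
25 | methyl 1β-(tert-butyldimethylsilyloxy)-4,4-(ethylenedioxy)-6α,8α-dihydroxy-15-nor-5α,7αH-eudesm-11(13)-en-12-oate | O[C@H]1C[C@@]2(C)[C@H](O[Si](C)(C)C(C)(C)C)CCC3(OCCO3)[C@@H]2[C@@H](O)[C@@H]1C(=C)C(=O)OC | intermediate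
26 | methyl 2-(hydroxymethyl)acrylate | C=C(CO)C(=O)OC | starting material
27 | methyl 2-[(tert-butyldimethylsilyloxy)methyl]acrylate | C=C(CO[Si](C)(C)C(C)(C)C)C(=O)OC | intermediate
28 | 2-[(tert-butyldimethylsilyloxy)methyl]acrylic acid | C=C(CO[Si](C)(C)C(C)(C)C)C(=O)O | intermediate
29 | methyl 1β-(tert-butyldimethylsilyloxy)-8α-{2-[(tert-butyldimethylsilyloxy)methyl]acryloyloxy}-4,4-(ethylenedioxy)-6α-hydroxy-15-nor-5α,7αH-eudesm-11(13)-en-12-oate | C=C(CO[Si](C)(C)C(C)(C)C)C(=O)O[C@H]1C[C@@]2(C)[C@H](O[Si](C)(C)C(C)(C)C)CCC3(OCCO3)[C@@H]2[C@@H](O)[C@@H]1C(=C)C(=O)OC | intermediate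
30 | methyl 1β,6α-dihydroxy-8α-[2-(hydroxymethyl)acryloyloxy]-4-oxo-15-nor-5α,7αH-eudesm-11(13)-en-12-oate (CNP0144895.1) | C=C(CO)C(=O)O[C@H]1C[C@@]2(C)[C@H](O)CCC(=O)[C@@H]2[C@@H](O)[C@@H]1C(=C)C(=O)OC | target

Total step count: 18. Longest linear sequence: 15 steps (steps 1, 3 to 14, 17 and 18); steps 2, 15 and 16 are convergent side branches.

The three steps most likely to fail are step 9, step 13 and step 3.

Risk at step 9 (key step): the alkylsamarium may be protonated before it reaches the hindered C4 ester, or the primary radical may add to the ring alkene, so that the iodide is lost without ring closure. The fallback replaces the reductive closure by an anionic one; it sets out from 13 and comes back to the route at 15. Displacement of iodide with PhSO2Na (DMF, 60 °C) should give the sulfone methyl (1R,6R)-6-[(1R)-1-(tert-butyldimethylsilyloxy)-3-(phenylsulfonyl)propyl]-3-(2-methoxy-2-oxoethyl)-6-methylcyclohex-3-ene-1-carboxylate F1. LiN(SiMe3)2 (3 equiv, THF, −78 → 0 °C) should then close ring A by Claisen-type acylation of the α-sulfonyl carbanion at the C4 ester and give the keto sulfone methyl 1β-(tert-butyldimethylsilyloxy)-4-oxo-3-(phenylsulfonyl)-13,15-dinor-5α-eudesm-7-en-12-oate F2, held as its enolate until work-up. Reductive desulfonylation of F2 with Al(Hg) in wet THF should then give 15.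

Risk at step 13: borane may attack from the β-face or at C7, or reduce the methyl ester. The fallback replaces hydroboration by hydroxyl-directed epoxidation and radical opening of the epoxide; it sets out from 20 and comes back to the route at 22. With VO(acac)2 (acac = pentane-2,4-dionate) and tBuOOH in CH2Cl2 at 0 °C, the 8α-hydroxyl should deliver the oxidant to its own face and give the epoxy alcohol methyl 1β-(tert-butyldimethylsilyloxy)-6α,7α-epoxy-4,4-(ethylenedioxy)-8α-hydroxy-13,15-dinor-5α-eudesman-12-oate F3. Cp2TiCl (trivalent titanium, made from Cp2TiCl2 and Mn powder) with 1,4-cyclohexadiene in THF should then cleave the C7–O bond homolytically to the tertiary C7 radical. Axial hydrogen-atom transfer to that radical from the α-face places the C11 arm equatorial and gives 22.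

Risk at step 3: enantiofacial or regiochemical control may be insufficient with this trisubstituted, doubly activated dienophile, or the acid may isomerise the skipped diene ester. The fallback gives up asymmetric catalysis; it sets out from 4 and 6 and comes back to the route at 7. An EtAlCl2-promoted Diels–Alder reaction (CH2Cl2, −78 °C) should give the racemate, that is 7 together with its enantiomer methyl (1S,6S)-6-formyl-3-(2-methoxy-2-oxoethyl)-6-methylcyclohex-3-ene-1-carboxylate F4. Preparative chromatography on a chiral stationary phase should then separate 7 from F4.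

Further compounds

F1 | step 9 | methyl (1R,6R)-6-[(1R)-1-(tert-butyldimethylsilyloxy)-3-(phenylsulfonyl)propyl]-3-(2-methoxy-2-oxoethyl)-6-methylcyclohex-3-ene-1-carboxylate | O=S(=O)(c1ccccc1)CC[C@@H](O[Si](C)(C)C(C)(C)C)[C@]2(C)CC=C(CC(=O)OC)C[C@H]2C(=O)OC
F2 | step 9 | methyl 1β-(tert-butyldimethylsilyloxy)-4-oxo-3-(phenylsulfonyl)-13,15-dinor-5α-eudesm-7-en-12-oate | C1(CC(=O)OC)=CC[C@@]2(C)[C@H](O[Si](C)(C)C(C)(C)C)CC(S(=O)(=O)c3ccccc3)C(=O)[C@@H]2C1
F3 | step 13 | methyl 1β-(tert-butyldimethylsilyloxy)-6α,7α-epoxy-4,4-(ethylenedioxy)-8α-hydroxy-13,15-dinor-5α-eudesman-12-oate | O[C@H]1C[C@@]2(C)[C@H](O[Si](C)(C)C(C)(C)C)CCC3(OCCO3)[C@@H]2[C@H]4O[C@]41CC(=O)OC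
F4 | step 3 | methyl (1S,6S)-6-formyl-3-(2-methoxy-2-oxoethyl)-6-methylcyclohex-3-ene-1-carboxylate | O=C[C@@]1(C)CC=C(CC(=O)OC)C[C@@H]1C(=O)OC
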